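The earlier runs and the new flask were generated by integration on assumed constants; scatter was added.

Start from the west run and choose the next flask from its climb: put everything in hot, feed slowly, or hold cold first.

| flask | starting complex | incoming ligand | leaving ligand | temperature | remark | time |
|---|---|---|---|---|---|---|
| south | 0.049 M | 3 equiv | 1 equiv | 55 °C | run made earlier |  |
| west | 0.049 M | 3 equiv | 0.50 equiv | 70 °C | run made earlier |  |
| south-east | 0.049 M | 3 equiv | 0.75 equiv | 55 °C | run made earlier |  |
| north | 0.049 M | 1.5 equiv | 1 equiv | 70 °C | run made earlier |  |
| alpha | 0.049 M | 3.00 equiv | 1.00 equiv |  | everything together at the start at 50 °C, warmed to 70 °C at 3.0 d | 4.0 d |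
| delta | 0.049 M (fed, over 3.0 d) | 3.00 equiv | 1.00 equiv | 70 °C | all else is in the flask from the start; the feed brings no volume worth counting | 4.0 d |
| beta | 0.049 M | 3.00 equiv | 1.00 equiv | 70 °C | everything together at the start | 4.0 d |
| eta | 0.049 M (fed, over 3.0 d) | 3.00 equiv | 1.00 equiv |  | the addition at 50 °C, then warmed to 70 °C; the feed brings no volume worth counting | 4.0 d |

| run | time / d | complex with two exchanged / % |
|---|---|---|
| south | 0.625 | 12.0 |
| south | 1.04 | 15.6 |
| south | 1.67 | 16.3 |
| south | 2.00 | 16.2 |
| south | 4.00 | 19.7 |
| south | 5.00 | 20.2 |
| south | 8.00 | 28.7 |
| west | 0.333 | 17.1 |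
| west | 0.625 | 20.1 |
| west | 1.04 | 24.4 |
| west | 1.25 | 28.4 |
| west | 1.67 | 32.3 |
| west | 2.08 | 33.5 |
| west | 2.50 | 36.6 |
| south-east | 0.250 | 3.4 |
| south-east | 0.625 | 12.5 |
| south-east | 1.25 | 14.7 |
| south-east | 2.00 | 15.7 |
| south-east | 4.00 | 19.9 |
| south-east | 5.00 | 20.5 |
| north | 0.500 | 12.7 |
| north | 1.04 | 19.1 |
| north | 1.25 | 21.5 |
| north | 2.08 | 31.1 |
| north | 2.50 | 31.9 |

(scatter of a reading: 1 percentage point)

1. which flask leads in amount of complex with two exchanged, in percent of the starting complex charged ("all alike" within 1.5 percentage points) (alpha / delta / beta / eta / all alike)
2. how much complex with two exchanged is there at the end, in percent of the starting complex charged: alpha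
3. how much complex with two exchanged is there at the end, in percent of the starting complex charged: delta
4. how much complex with two exchanged is there at the end, in percent of the starting complex charged: beta
5. how much complex with two exchanged is there at the end, in percent of the starting complex charged: eta



Follow one molecule of starting complex and ask for its chance of not yet being complex with two exchanged. The west run reads 20.1% of that complex at 0.625 d and 36.6% at 2.50 d, so the chance falls with a constant of 0.123 /d. Running this back to the start leaves an early burst of 13.7%. The north run, with 1.5 equiv of incoming ligand, reads about the same constant, 0.124 /d. The south run at 55 °C reads 0.0253 /d. Extend the logarithm of the constant downward by a third of that temperature span, and 50 °C gets 0.0149 /d. Each of these is a reading with its scatter.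

Now multiply constant by time at each temperature and add. For beta this gives 0.493, the exposure of a molecule. Its chance of having arrived is one minus the share missed by the burst times exp(−exposure). Count a fed molecule from its mean entry, half way through the feed, and assume the burst survives feeding. Delta then has 0.308, alpha 0.168 and eta 0.146. My reckoning gives beta 47.3%, delta 36.6%, alpha 27.1% and eta 25.4%. So charge everything together at 70 °C, because beta has the largest exposure. Drop the cold hold too: in alpha, 3.0 d at 50 °C add 0.0447, less than the 0.123 from the hot day.

The forecast names beta, with beta 46%, delta 37%, alpha 27% and eta 26%, and adds: “This assumes feeding leaves the burst unchanged, which is uncertain.”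

The flask that leads is beta, at 42.4%; delta gives 33.2%, alpha 30.9% and eta 28.2%, the order of the exposures 0.493, 0.308, 0.168 and 0.146.

    starting complex + incoming ligand → leaving ligand + complex with one exchanged (k = 3.03 /M/h, Ea = 63.0 kJ/mol)
    complex with one exchanged + incoming ligand → leaving ligand + complex with two exchanged (k = 1.14 /M/h, Ea = 91.0 kJ/mol)
    complex with two exchanged + incoming ligand ⇌ leaving ligand + complex with three exchanged (K = 9.53, k = 3.44 /M/h, Ea = 71.0 kJ/mol, ΔH = −27.0 kJ/mol)
    (constants at 70 °C)

Take eta's neighbour charged with 1.80 equiv of incoming ligand. Keep its exposure at 0.146, but run the north run's first reading back to the start the same way: the north run, with 1.5 equiv of incoming ligand, reads a burst of 7.11%, a reading with its scatter, and with that burst the reckoning gives 19.7% for the neighbour. That neighbour flask ends at 26.1% of complex with two exchanged, against 28.2% in eta, and complex with one exchanged stands there at 47.0%, against 20.0% in eta.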